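**Plan**
- Target: 3β-acetoxylabda-7,13E-dien-15-oic acid (labdane numbering). Retrosynthetic cuts: C13=C14 (olefination), C11–C12 (C11 borane plus bromoacetone), C9=C11 (methylenation of a C9 ketone), C3–C4 (radical closure of ring A), C10–C1 and C10–CH3 (two enolate alkylations).
- Enabling feature: ring B (C5–C10), with its methyl on the C7=C8 alkene and oxygen at C9, is the cyclohexenone of (R)-carvone. The isopropenyl carbon of carvone is C4 with one geminal methyl in place, so ring A lacks only one hydrogen on the =CH2 and the C3–C4 bond.
- Forward order: ring B is bought as carvone; C10 is made quaternary (methyl, then an allyl arm oxidised to the C3 aldehyde); ring A closes by hydrogen-atom-transfer radical cyclisation; the chain is joined as C11, then C12/C13/C16, then C14/C15; acetate and acid are set last.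
- Stereochemistry: C5 from (R)-carvone; C10 by alkylation anti to isopropenyl; C3 from the chair of the radical closure; C9 by α-face hydroboration anti to the C10 methyl; 13E from the Horner–Wadsworth–Emmons reaction.

Key step: step 5

Remark: 4 is carried on as its mixture of C6 epimers (trans epimer drawn), since step 2 re-enolises that centre. Ring carbons C1–C11 are numbered alike in the drimane and labdane names used. Building blocks whose atoms reach the target carry compound numbers; other reagents are named on the reagent lines.

Step 1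
Reactants: 1 (R)-carvone; 2 iodomethane
Product: 4 6-methylcarvone [(5R,6S)-2,6-dimethyl-5-(prop-1-en-2-yl)cyclohex-2-en-1-one as major epimer], via lithium dienolate 3 (not isolated)
Conditions: LDA, THF, −78 °C; then MeI, −78 → 0 °C
Reagents that add atoms: iodomethane (2), CI
Why: Kinetic α′-deprotonation should give the cross-conjugated lithium dienolate, which undergoes enolate C-alkylation with iodomethane; the configuration of the new centre is of no consequence because it is re-enolised in step 2.

Step 2
Reactants: 4 6-methylcarvone; 5 allyl bromide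
Product: 7 (5S,6S)-6-allyl-2,6-dimethyl-5-(prop-1-en-2-yl)cyclohex-2-en-1-one (allyl trans to isopropenyl), via lithium enolate 6 (not isolated)
Conditions: LDA, THF, −78 → 0 °C; then allyl bromide, DMPU, −78 °C → rt
Reagents that add atoms: allyl bromide (5), C=CCBr
Why: Enolate alkylation of the tetrasubstituted α′-enolate with a reactive allylic bromide should take place on the face opposite the neighbouring isopropenyl group (1,2-induction), which sets the quaternary C10 with the three-carbon arm trans and the methyl cis to isopropenyl.

Step 3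
Reactants: 7 (5S,6S)-6-allyl-2,6-dimethyl-5-(prop-1-en-2-yl)cyclohex-2-en-1-one
Product: 9 (5S,6S)-6-(3-hydroxypropyl)-2,6-dimethyl-5-(prop-1-en-2-yl)cyclohex-2-en-1-one, via alkyl(disiamyl)borane 8 (not isolated)
Conditions: Sia2BH (from BH3·THF and 2-methylbut-2-ene), THF, 0 °C; then NaBO3·4H2O, H2O, rt
Reagents that add atoms: sodium perborate, [Na+].[Na+].O[B-]1(O)OO[B-](O)(O)OO1
Why: Anti-Markovnikov hydroboration–oxidation with a bulky dialkylborane should pick the monosubstituted allyl double bond over the 1,1-disubstituted isopropenyl group, the electron-poor enone alkene and the hindered conjugated ketone, and perborate oxidises the C–B bond without the alkaline peroxide that would epoxidise the enone.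

Step 4
Reactants: 9 (5S,6S)-6-(3-hydroxypropyl)-2,6-dimethyl-5-(prop-1-en-2-yl)cyclohex-2-en-1-one
Product: 10 3-[(1S,6S)-1,3-dimethyl-2-oxo-6-(prop-1-en-2-yl)cyclohex-3-en-1-yl]propanal
Conditions: Dess–Martin periodinane, NaHCO3, CH2Cl2, 0 °C → rt
Reagents that add atoms: none
Why: Dess–Martin oxidation of the primary alcohol under buffered, non-basic conditions should stop at the aldehyde and leave the enone, the isopropenyl group and both stereocentres untouched.

Step 5
Reactants: 10 3-[(1S,6S)-1,3-dimethyl-2-oxo-6-(prop-1-en-2-yl)cyclohex-3-en-1-yl]propanal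
Product: 11 3β-hydroxy-11-nordrim-7-en-9-one [(4aS,6S,8aS)-6-hydroxy-2,5,5,8a-tetramethyl-4a,5,6,7,8,8a-hexahydronaphthalen-1(4H)-one]
Conditions: Fe(acac)3 (30 mol %), PhSiH3, EtOH, 60 °C, Ar
Reagents that add atoms: none
Why: The iron hydride formed from Fe(acac)3 and PhSiH3 should transfer a hydrogen atom to the =CH2 terminus of the isopropenyl group, which creates the second C4 methyl and a nucleophilic tertiary radical at C4; this radical adds to the aldehyde carbon C3, and the alkoxy radical is reduced and protonated in the alcoholic medium, which drains the reversible addition toward the alcohol. The closest known reaction type is the metal-hydride HAT-initiated radical cyclisation of alkene-tethered ketones, together with the iron-mediated HAT addition of alkenes to aldehydes. Ring A closes in the 6-exo-trig mode onto the C=O bond, through a chair that can only be trans-fused because the tether carbons C1 and C4 are held trans on ring B by the fixed centres C10 and C5. C3 is the only new stereocentre and is controlled by this chair, in which the C–O bond takes the equatorial position to avoid the axial hydrogens on C1 and C5, so the 3β-alcohol should predominate. The step needs chemoselective HAT to the isopropenyl group beside the enone; this is secured because the electron-rich 1,1-disubstituted alkene is the fast acceptor and gives a tertiary radical, while the trisubstituted electron-poor enone reacts slowly and is out of reach of the C4 radical for any unstrained ring.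

Step 6
Reactants: 11 3β-hydroxy-11-nordrim-7-en-9-one
Product: 12 3β-(tert-butyldimethylsilyloxy)-11-nordrim-7-en-9-one
Conditions: TBSOTf, 2,6-lutidine, CH2Cl2, −78 → 0 °C
Reagents that add atoms: tert-butyldimethylsilyl triflate, CC(C)(C)[Si](C)(C)OS(=O)(=O)C(F)(F)F
Why: Silyl ether formation with the reactive silyl triflate should cap the hindered equatorial C3 alcohol, while the weak base leaves the ketone, which has no α′ hydrogen, unenolised.

Step 7
Reactants: 12 3β-(tert-butyldimethylsilyloxy)-11-nordrim-7-en-9-one; 13 methyltriphenylphosphonium bromide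
Product: 14 3β-(tert-butyldimethylsilyloxy)drima-7,9(11)-diene (exocyclic C9=C11 methylene conjugated with C7=C8)
Conditions: Ph3PCH3Br, KOtBu, toluene, 90 °C
Reagents that add atoms: methyltriphenylphosphonium bromide (13), C[P+](c1ccccc1)(c1ccccc1)c1ccccc1.[Br-]
Why: Wittig methylenation with salt-free methylenetriphenylphosphorane at elevated temperature is the standard answer to hindered ketones, and the C9 carbonyl cannot enolise toward the quaternary C10, so the silyl ether and all stereocentres should pass unchanged.

Step 8
Reactants: 14 3β-(tert-butyldimethylsilyloxy)drima-7,9(11)-diene; 15 bromoacetone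
Product: 17 3β-(tert-butyldimethylsilyloxy)-14,15-dinorlabd-7-en-13-one, via B-alkyl-9-BBN adduct 16 (not isolated)
Conditions: 9-BBN, THF, 0 → 65 °C; then bromoacetone, potassium 2,6-di-tert-butylphenoxide, THF, 0 °C → rt
Reagents that add atoms: bromoacetone (15), CC(=O)CBr
Why: Hydroboration places boron on the terminal C11 and delivers hydrogen to C9 from the α face, anti to the axial C10 methyl (9α-H, equatorial C11); Brown's base-induced alkylation of α-bromo ketones by B-alkyl-9-BBN then lets the bromoacetone carbanion add to boron, the primary C11 group migrate to carbon with loss of bromide, and the boron enolate be protonated by the phenol to give the C11–C12 bond.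

Step 9
Reactants: 17 3β-(tert-butyldimethylsilyloxy)-14,15-dinorlabd-7-en-13-one; 18 allyl diethylphosphonoacetate
Product: 19 allyl 3β-(tert-butyldimethylsilyloxy)labda-7,13E-dien-15-oate
Conditions: allyl diethylphosphonoacetate, NaH, THF, 0 → 65 °C
Reagents that add atoms: allyl diethylphosphonoacetate (18), C=CCOC(=O)CP(=O)(OCC)OCC
Why: Horner–Wadsworth–Emmons olefination of the methyl ketone with the stabilised phosphonate anion should favour the 13E enoate (ester trans to the larger C12 chain), and the minor 13Z ester is to be removed by chromatography.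

Step 10
Reactants: 19 allyl 3β-(tert-butyldimethylsilyloxy)labda-7,13E-dien-15-oate
Product: 20 allyl 3β-hydroxylabda-7,13E-dien-15-oate
Conditions: 48% aq. HF, MeCN/THF, rt
Reagents that add atoms: none
Why: Fluoride-driven desilylation should free the C3 alcohol under conditions that the allyl ester, the trisubstituted ring alkene and the enoate geometry tolerate.

Step 11
Reactants: 20 allyl 3β-hydroxylabda-7,13E-dien-15-oate; 21 acetic anhydride
Product: 22 allyl 3β-acetoxylabda-7,13E-dien-15-oate
Conditions: Ac2O, pyridine, DMAP (cat.), CH2Cl2, rt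
Reagents that add atoms: acetic anhydride (21), CC(=O)OC(C)=O
Why: DMAP-catalysed acylation of the equatorial secondary alcohol should give the acetate with retention at C3, as no C–O bond at the stereocentre is broken.

Step 12
Reactants: 22 allyl 3β-acetoxylabda-7,13E-dien-15-oate
Product: 23 3β-acetoxylabda-7,13E-dien-15-oic acid (CNP0264606.2)
Conditions: Pd(PPh3)4 (5 mol %), morpholine, THF, rt; dilute acid work-up
Reagents that add atoms: none
Why: Palladium(0)-catalysed allyl ester cleavage (Tsuji–Trost allyl transfer to morpholine) should release the acid under neutral conditions that spare the non-allylic C3 acetate and both alkenes.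

**Compound list**
1 | (R)-carvone | CC1=CC[C@H](CC1=O)C(C)=C | starting material
2 | iodomethane | CI | starting material
3 | lithium dienolate of 1 (C1–C6 enolate) | [Li]OC1=C[C@H](C(C)=C)CC=C1C | intermediate
4 | 6-methylcarvone, (5R,6S) major epimer drawn | C[C@H]1[C@H](C(C)=C)CC=C(C)C1=O | intermediate
5 | allyl bromide | C=CCBr | starting material
6 | lithium enolate of 4 | [Li]OC1=C(C)[C@H](C(C)=C)CC=C1C | intermediate
7 | (5S,6S)-6-allyl-2,6-dimethyl-5-(prop-1-en-2-yl)cyclohex-2-en-1-one | C=CC[C@@]1(C)[C@H](C(C)=C)CC=C(C)C1=O | intermediate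
8 | bis(3-methylbutan-2-yl)borane adduct of 7 at the allyl terminus | CC(C)C(C)B(CCC[C@@]1(C)[C@H](C(C)=C)CC=C(C)C1=O)C(C)C(C)C | intermediate
9 | (5S,6S)-6-(3-hydroxypropyl)-2,6-dimethyl-5-(prop-1-en-2-yl)cyclohex-2-en-1-one | OCCC[C@@]1(C)[C@H](C(C)=C)CC=C(C)C1=O | intermediate
10 | 3-[(1S,6S)-1,3-dimethyl-2-oxo-6-(prop-1-en-2-yl)cyclohex-3-en-1-yl]propanal | O=CCC[C@@]1(C)[C@H](C(C)=C)CC=C(C)C1=O | intermediate
11 | 3β-hydroxy-11-nordrim-7-en-9-one | O[C@H]1CC[C@]2(C)C(=O)C(C)=CC[C@H]2C1(C)C | intermediate
12 | 3β-(tert-butyldimethylsilyloxy)-11-nordrim-7-en-9-one | CC(C)(C)[Si](C)(C)O[C@H]1CC[C@]2(C)C(=O)C(C)=CC[C@H]2C1(C)C | intermediate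
13 | methyltriphenylphosphonium bromide | C[P+](c1ccccc1)(c1ccccc1)c1ccccc1.[Br-] | starting material
14 | 3β-(tert-butyldimethylsilyloxy)drima-7,9(11)-diene | CC(C)(C)[Si](C)(C)O[C@H]1CC[C@]2(C)C(=C)C(C)=CC[C@H]2C1(C)C | intermediate
15 | bromoacetone | CC(=O)CBr | starting material
16 | B-[3β-(tert-butyldimethylsilyloxy)drim-7-en-11-yl]-9-borabicyclo[3.3.1]nonane (9α-H) | CC(C)(C)[Si](C)(C)O[C@H]1CC[C@]2(C)[C@@H](CB3C4CCCC3CCC4)C(C)=CC[C@H]2C1(C)C | intermediate
17 | 3β-(tert-butyldimethylsilyloxy)-14,15-dinorlabd-7-en-13-one | CC(C)(C)[Si](C)(C)O[C@H]1CC[C@]2(C)[C@@H](CCC(C)=O)C(C)=CC[C@H]2C1(C)C | intermediate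
18 | allyl diethylphosphonoacetate | C=CCOC(=O)CP(=O)(OCC)OCC | starting material
19 | allyl 3β-(tert-butyldimethylsilyloxy)labda-7,13E-dien-15-oate | CC(C)(C)[Si](C)(C)O[C@H]1CC[C@]2(C)[C@@H](CC/C(C)=C/C(=O)OCC=C)C(C)=CC[C@H]2C1(C)C | intermediate
20 | allyl 3β-hydroxylabda-7,13E-dien-15-oate | O[C@H]1CC[C@]2(C)[C@@H](CC/C(C)=C/C(=O)OCC=C)C(C)=CC[C@H]2C1(C)C | intermediate
21 | acetic anhydride | CC(=O)OC(C)=O | starting material
22 | allyl 3β-acetoxylabda-7,13E-dien-15-oate | CC(=O)O[C@H]1CC[C@]2(C)[C@@H](CC/C(C)=C/C(=O)OCC=C)C(C)=CC[C@H]2C1(C)C | intermediate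
23 | 3β-acetoxylabda-7,13E-dien-15-oic acid (CNP0264606.2) | CC(=O)O[C@H]1CC[C@]2(C)[C@@H](CC/C(C)=C/C(=O)O)C(C)=CC[C@H]2C1(C)C | target

**Step count and risks**
Total step count: 12. Longest linear sequence: 12 steps, fully linear from (R)-carvone.

Steps most likely to fail:

Step 5. The C4 radical may close ring A without telling apart the two faces of the aldehyde carbon (axial against equatorial C–O in the chair), so the 3α-alcohol could accompany or outweigh the 3β-alcohol. The fallback sets out from 10 and sets C3 by hydride reduction instead of by the radical transition state. The cyclisation is run as in step 5, and the crude mixture of 11 and its epimer 3α-hydroxy-11-nordrim-7-en-9-one F1 is oxidised with Dess–Martin periodinane to 11-nordrim-7-ene-3,9-dione F2. NaBH4 in MeOH/CH2Cl2 at −78 °C should then reduce the saturated C3 ketone in preference to the conjugated, doubly flanked C9 ketone. Hydride entering axially gives the equatorial 3β-alcohol, and the route is rejoined at 11.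

Step 8. The bromoacetone carbanion may fail to engage the hindered boron, or a ring B–C bond of the bicyclononane may migrate in place of the β-branched C11 group. The fallback sets out from 14 and forms C11–C12 by an organolithium opening of an epoxide.
- Hydroboration with 9-BBN as before, followed by perborate oxidation of 16, should give 3β-(tert-butyldimethylsilyloxy)drim-7-en-11-ol F3.
- Appel iodination (I2, PPh3, imidazole) converts it into 3β-(tert-butyldimethylsilyloxy)-11-iododrim-7-ene F4.
- Iodine–lithium exchange (t-BuLi, Et2O/pentane, −78 °C) and BF3·OEt2-promoted opening of propylene oxide at its CH2 terminus give 3β-(tert-butyldimethylsilyloxy)-14,15-dinorlabd-7-en-13-ol F5 as a mixture of C13 epimers.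
- Dess–Martin oxidation returns the route to 17.

Step 7. The ylide may add too slowly to the doubly flanked C9 carbonyl and instead deprotonate C6 to the dienolate, which would return the ketone unchanged. The fallback sets out from 12 and uses a Peterson olefination. Trimethylsilylmethyllithium with anhydrous CeCl3 (THF, −78 °C) should add to the carbonyl from the α face to give 3β-(tert-butyldimethylsilyloxy)-9-(trimethylsilylmethyl)-11-nordrim-7-en-9-ol F6. Elimination with KH in THF returns the route to 14.

**Further compounds**
F1 | step 5 | 3α-hydroxy-11-nordrim-7-en-9-one | O[C@@H]1CC[C@]2(C)C(=O)C(C)=CC[C@H]2C1(C)C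
F2 | step 5 | 11-nordrim-7-ene-3,9-dione | O=C1CC[C@]2(C)C(=O)C(C)=CC[C@H]2C1(C)C
F3 | step 8 | 3β-(tert-butyldimethylsilyloxy)drim-7-en-11-ol | CC(C)(C)[Si](C)(C)O[C@H]1CC[C@]2(C)[C@@H](CO)C(C)=CC[C@H]2C1(C)C
F4 | step 8 | 3β-(tert-butyldimethylsilyloxy)-11-iododrim-7-ene | CC(C)(C)[Si](C)(C)O[C@H]1CC[C@]2(C)[C@@H](CI)C(C)=CC[C@H]2C1(C)C
F5 | step 8 | 3β-(tert-butyldimethylsilyloxy)-14,15-dinorlabd-7-en-13-ol (C13 epimers) | CC(C)(C)[Si](C)(C)O[C@H]1CC[C@]2(C)[C@@H](CCC(C)O)C(C)=CC[C@H]2C1(C)C
F6 | step 7 | 3β-(tert-butyldimethylsilyloxy)-9-(trimethylsilylmethyl)-11-nordrim-7-en-9-ol (9β-OH expected) | CC(C)(C)[Si](C)(C)O[C@H]1CC[C@]2(C)[C@](O)(C[Si](C)(C)C)C(C)=CC[C@H]2C1(C)C
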